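At 10 h I wanted to know where one molecule of starting material would sit in the flask asked about, which repeats the south-east run.

the same everywhere: starting material 0.10 M
- south-east: reagent 1 equiv; second substrate 1 equiv; protic impurity 0.010 M; the very flask that is asked about, followed so far
- north: reagent 1 equiv; second substrate 1 equiv; protic impurity 0.015 M; run made earlier
- flask: reagent 1.00 equiv; second substrate 1.00 equiv; protic impurity 0.0100 M; time 10 h

| run | time / h | starting material / % | target / % |
|---|---|---|---|
| south-east | 0.417 | 86.4 | 12.0 |
| south-east | 0.667 | 82.0 | 18.0 |
| south-east | 1.00 | 78.2 | 20.8 |
| south-east | 2.00 | 73.8 | 25.4 |
| south-east | 3.00 | 72.4 | 26.8 |
| south-east | 5.00 | 71.9 | 28.1 |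
| north | 0.500 | 86.1 | 15.7 |
| north | 1.00 | 78.7 | 21.3 |
| north | 1.50 | 75.9 | 24.2 |
| north | 2.50 | 73.2 | 26.7 |
| north | 4.00 | 71.0 | 28.6 |
| north | 8.00 | 71.6 | 27.4 |

(standard deviation of a reading: 1 percentage point)

1. the state of affairs at 10 h: stopped, and by what, or still going (forward and back rates have come level / all of the starting material has reacted / the reagent has run out first / it is still moving)
2. conversion of starting material at 10 h
3. amount of target at 10 h, in percent of the starting material charged

- steps that have been proposed: starting material + reagent <-> target; second substrate + protic impurity -> quenched substrate; second substrate + reagent <-> second product
- the reaction counts as stopped when no species that holds the starting material changes by six tenths of a point or more over the second half of the time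

The proposed steps let that molecule be starting material or target, while second substrate competes for the same reagent and protic impurity quenches second substrate. In the south-east run at 5.00 h the two columns summed to 100%, so I counted no third form, and the molecule's odds of being target read 0.391. Was that a resting value? Taking 28.1% as the plateau, target's gap shrank from 16 percentage points at 0.417 h to 2.7 points at 2.00 h, which gives a relaxation time of 0.887 h. The asked time is 11.3 such times, so I committed to a stopped flask, with forward and back rates level and conversion equal to target.

The weak link was a single reading, good to 1 point. The same relaxation time left a gap of about 0.87 points at 3.00 h, so that reading could join in. The mean of the two ratios of target over starting material in the south-east run I took as a reading of the resting odds, 0.380, a conditional equilibrium constant times free reagent. The north run's reading at 8.00 h, with more impurity, gave 0.383. My number for conversion and for target was odds over one plus odds, 27.6%.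

The forecast said forward and back rates have come level, with conversion 28% and target 28%: “The runs look like a plain equilibrium, not reagent exhaustion.”

The flask gave conversion 27.2% and target 27.2%, the state being: forward and back rates have come level. Reagent still there in the flask at 10.0 h stood at 10% of its charge. Dividing the resting odds by that free reagent gives 36.8 /M, a reading of what each unit of free reagent buys in odds.

    starting material + reagent ⇌ target (K = 36.0 /M, k = 0.0900 /M/min)
    second substrate + protic impurity → quenched substrate (k = 0.920 /M/min)
    second substrate + reagent ⇌ second product (K = 220 /M, k = 0.310 /M/min)

The same flask with 4.00 equiv of reagent kept 55.3% of that charge free, 0.221 M, so the reckoning gives odds of 8.14 and target 89.1%. The simulation gave 88.8%.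

The readings stem from a simulated flask with constants of no real substance.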